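## Retrosynthetic overview
1. The α-senecioyloxy-β,γ-unsaturated ketone is disconnected at the ester C–O bond and the isopropenyl C=C. This leads back to an (S)-α,β-epoxy ketone plus senecioic acid (acylative eliminative epoxide opening). The Cα–O bond and its configuration are carried through unchanged.
2. The (S)-epoxy ketone comes from the achiral 8-senecioyl enone by chiral-dioxirane epoxidation (ketone organocatalyst and Oxone). This step sets the only stereocentre.
3. The enone is disconnected at the C8–acyl bond (Friedel–Crafts) to 5,7-dimethoxycoumarin and senecioyl chloride.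
4. Rings: the coumarin bicycle is bought intact. The only rings formed are transient: the oxirane (step 2), then a 1,3-dioxolan-2-ylium ring (step 3) that is opened again to give the target.

Assumption: CIP analysis of the given SMILES gives (S). The known D-fructose-derived diacetate ketone (two steps from the commercial Shi ketone) is counted as a catalyst, not as a starting material.

## Route

Step 1
Reactants: 1 5,7-dimethoxy-2H-chromen-2-one (limettin); 2 3-methylbut-2-enoyl chloride (senecioyl chloride)
Product: 3 5,7-dimethoxy-8-(3-methylbut-2-enoyl)-2H-chromen-2-one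
Conditions: SnCl4 (2.5 equiv), ClCH2CH2Cl, 0 °C → rt; aq NaHCO3 work-up
Reagents that add atoms: none
Why: Friedel–Crafts acylation goes to C8 because C8 is ortho/para-activated by both methoxy groups like C6 but is flanked by only one freely rotating OMe, while SnCl4 is too mild to cleave the ortho-OMe and the two blocked ortho positions rule out Nazarov/indanone closure of the aryl vinyl ketone.

Step 2
Reactants: 3 5,7-dimethoxy-8-(3-methylbut-2-enoyl)-2H-chromen-2-one
Product: 4 8-{[(2S)-3,3-dimethyloxiran-2-yl]carbonyl}-5,7-dimethoxy-2H-chromen-2-one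
Conditions: D-fructose-derived 4,5-di-O-acetyl-1,2-O-isopropylidene ketone (Shi diacetate catalyst, 25 mol %), Oxone, NaHCO3, Bu4NHSO4 (cat.), MeCN/aq Na2EDTA, 0 °C → rt; recrystallise
Reagents that add atoms: Oxone (active component potassium peroxymonosulfate), [K+].[O-]S(=O)(=O)OO
Why: In this Shi epoxidation the chiral dioxirane reacts through a spiro transition state that puts the single olefinic H in the hindered quadrant (small β-methyls and a large Cα substituent favour spiro over planar), so the D-series catalyst delivers oxygen in the sense that gives (R) for Me2C=CH–alkyl, which reads (S) here because C(=O)Ar outranks CMe2O; the acetate-bearing ketone resists Baeyer–Villiger decay and tolerates conjugated acceptors, and the coumarin 3,4-bond is far less nucleophilic than Me2C=CH.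

Step 3
Reactants: 4 8-{[(2S)-3,3-dimethyloxiran-2-yl]carbonyl}-5,7-dimethoxy-2H-chromen-2-one; 5 3-methylbut-2-enoic acid (senecioic acid)
Product: 8 (2S)-1-(5,7-dimethoxy-2-oxo-2H-chromen-8-yl)-3-methyl-1-oxobut-3-en-2-yl 3-methylbut-2-enoate (target), via senecioyl triflate 6 (not isolated), via dioxolan-2-ylium triflate 7 (not isolated)
Conditions: 5 (1.3 equiv), Tf2O (1.25 equiv), DTBMP (1.4 equiv), CH2Cl2, −78 → 0 °C; then 4, −78 °C; then 2,6-lutidine (2 equiv), −78 → −20 °C; cold aq NaHCO3 quench
Reagents that add atoms: none
Why: Proposed new method: acylative eliminative epoxide opening, in which acyl triflate 6 O-acylates the oxirane oxygen, the tertiary Cβ–O bond ionises with anchimeric capture by the new ester carbonyl to give the vinylogously stabilised 1,3-dioxolan-2-ylium ion 7 (this capture, together with the weak electron push of an acylated oxygen, suppresses the semipinacol 1,2-aroyl shift usual for Lewis-acid-treated epoxy ketones), and the hindered pyridine then removes one of six exposed methyl protons rather than the single shielded and stereoelectronically misaligned Hα, releasing the isopropenyl group and leaving the senecioate on Cα, whose C–O bond is never broken so (S) is retained; the closest known reaction types are the Meerwein-type ring expansion of epoxides with acylium ions to dioxolanylium salts and the silyl triflate/hindered-amine isomerisation of trisubstituted epoxides to allylic silyl ethers.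

## Compound list
1 | 5,7-dimethoxy-2H-chromen-2-one (limettin, citropten) | COc1cc(OC)c2ccc(=O)oc2c1 | starting material
2 | 3-methylbut-2-enoyl chloride | CC(C)=CC(=O)Cl | starting material
3 | 5,7-dimethoxy-8-(3-methylbut-2-enoyl)-2H-chromen-2-one | CC(C)=CC(=O)c1c(OC)cc(OC)c2ccc(=O)oc12 | intermediate
4 | 8-{[(2S)-3,3-dimethyloxiran-2-yl]carbonyl}-5,7-dimethoxy-2H-chromen-2-one | CC1(C)O[C@@H]1C(=O)c2c(OC)cc(OC)c3ccc(=O)oc23 | intermediate
5 | 3-methylbut-2-enoic acid | CC(C)=CC(=O)O | starting material
6 | 3-methylbut-2-enoyl trifluoromethanesulfonate (not isolated) | CC(C)=CC(=O)OS(=O)(=O)C(F)(F)F | intermediate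
7 | (5S)-5-[(5,7-dimethoxy-2-oxo-2H-chromen-8-yl)carbonyl]-4,4-dimethyl-2-(2-methylprop-1-en-1-yl)-1,3-dioxolan-2-ylium triflate (not isolated) | CC(C)=CC1=[O+]C(C)(C)[C@H](O1)C(=O)c2c(OC)cc(OC)c3ccc(=O)oc23.[O-]S(=O)(=O)C(F)(F)F | intermediate
8 | (2S)-1-(5,7-dimethoxy-2-oxo-2H-chromen-8-yl)-3-methyl-1-oxobut-3-en-2-yl 3-methylbut-2-enoate | C=C(C)[C@H](OC(=O)C=C(C)C)C(=O)c1c(OC)cc(OC)c2ccc(=O)oc12 | target

## Totals and risks
Total step count: 3. Longest linear sequence: 3.

**Step 3 (the proposed new step).**
- Failure modes:
  - a 1,2-aroyl shift to the β-keto aldehyde;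
  - loss of Hα to give the tetrasubstituted enol ester, which destroys the stereocentre;
  - capture of the tertiary cation by the 7-OMe oxygen, giving a chromanone after demethylation;
  - survival of 7 until the quench, giving a hydroxy ester.
- Fallback (known chemistry): it sets out from 4 and returns at 8. Compound 4 is isomerised with TMSOTf/2,6-lutidine in CH2Cl2 at −78 °C (silyl triflate/amine epoxide-to-allyl silyl ether isomerisation) to 5,7-dimethoxy-8-[(2S)-3-methyl-2-(trimethylsilyloxy)but-3-enoyl]-2H-chromen-2-one F4. The silyl ether is cleaved with 1 M HCl/THF at 0 °C to 8-[(2S)-2-hydroxy-3-methylbut-3-enoyl]-5,7-dimethoxy-2H-chromen-2-one F5. F5 is esterified with 5 under Steglich conditions (DCC, cat. DMAP, CH2Cl2, 0 °C) to give 8.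

**Step 2.**
- Failure modes: slow turnover on the hindered, acceptor-substituted olefin, catalyst decay, or insufficient ee.
- Fallback: it sets out from 3 and returns at 8, bypassing 4–7. γ-Deprotonation of the s-cis enone with KHMDS (THF, −78 °C) and O-acylation with 2 gives (1Z)-1-(5,7-dimethoxy-2-oxo-2H-chromen-8-yl)-3-methylbuta-1,3-dien-1-yl 3-methylbut-2-enoate F2. Epoxidation of its enol-ester C=C with the enantiomeric (L-fructose-derived) Shi ketone and Oxone at pH 10.5 (DMM/MeCN, 0 °C) gives (2R,3S)-2-(5,7-dimethoxy-2-oxo-2H-chromen-8-yl)-3-(prop-1-en-2-yl)oxiran-2-yl 3-methylbut-2-enoate F3. Catalytic p-TsOH in CH2Cl2 at 0 °C then cleaves the C(aryl)–O bond and shifts the acyl group to the neighbouring oxygen, with retention at the carbinol carbon, giving 8.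
- The fallback's own risk is competing epoxidation of the distal isopropenyl bond.

**Step 1.**
- Failure modes: formation of the C6 isomer, or Lewis-acid demethylation of the 7-OMe followed by oxa-Michael closure to a chromanone.
- Fallback: it sets out from 1 and returns at 3. Iodination with NIS and cat. TFA in MeCN gives 8-iodo-5,7-dimethoxy-2H-chromen-2-one F1, whose regiochemistry is checked by NOE and which is purified by crystallisation. Carbonylative Suzuki–Miyaura coupling with 2-methylprop-1-enylboronic acid pinacol ester (CO 1 atm, PdCl2(dppf), K2CO3, anisole, 80 °C) then installs the enone under non-acidic conditions to give 3.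

## Further compounds
F1 | step 1 | 8-iodo-5,7-dimethoxy-2H-chromen-2-one | COc1cc(OC)c2ccc(=O)oc2c1I
F2 | step 2 | (1Z)-1-(5,7-dimethoxy-2-oxo-2H-chromen-8-yl)-3-methylbuta-1,3-dien-1-yl 3-methylbut-2-enoate | C=C(C)/C=C(\OC(=O)C=C(C)C)c1c(OC)cc(OC)c2ccc(=O)oc12
F3 | step 2 | (2R,3S)-2-(5,7-dimethoxy-2-oxo-2H-chromen-8-yl)-3-(prop-1-en-2-yl)oxiran-2-yl 3-methylbut-2-enoate | C=C(C)[C@@H]1O[C@@]1(OC(=O)C=C(C)C)c2c(OC)cc(OC)c3ccc(=O)oc23
F4 | step 3 | 5,7-dimethoxy-8-[(2S)-3-methyl-2-(trimethylsilyloxy)but-3-enoyl]-2H-chromen-2-one | C=C(C)[C@H](O[Si](C)(C)C)C(=O)c1c(OC)cc(OC)c2ccc(=O)oc12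
F5 | step 3 | 8-[(2S)-2-hydroxy-3-methylbut-3-enoyl]-5,7-dimethoxy-2H-chromen-2-one | C=C(C)[C@H](O)C(=O)c1c(OC)cc(OC)c2ccc(=O)oc12
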